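The constants were drawn at random within sensible limits, and the outcome is calculated.

In 100 min a catalyst that dies while it works can carry a ring of isomers a limited way, so I count how far it gets. In delta and epsilon, free catalyst moves substrate round through target, isomer of the product A and isomer of the product B, and is lost to impurity and to substrate.

| flask | substrate | free catalyst | impurity | time |
|---|---|---|---|---|
| delta | 3.0 M | 300 mM | 90 mM | 100 min |
| epsilon | 3.0 M | 300 mM | 69 mM | 100 min |

    target + free catalyst ⇌ isomer of the product A + free catalyst, rate k1*[free catalyst]*[target] forward; the back reaction follows from the equilibrium constant (K1 = 1.40, k1 = 0.353 M⁻¹ min⁻¹)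
    isomer of the product B + free catalyst ⇌ substrate + free catalyst, rate k2*[free catalyst]*[isomer of the product B] forward; the back reaction follows from the equilibrium constant (k2 = 1.20 M⁻¹ min⁻¹)
    free catalyst + impurity → spent catalyst A (k3 = 535 M⁻¹ min⁻¹)
    substrate + free catalyst ⇌ target + free catalyst, rate k4*[substrate]*[free catalyst] forward; the back reaction follows from the equilibrium constant (K4 = 0.516, k4 = 0.264 M⁻¹ min⁻¹)
    substrate + free catalyst → spent catalyst B (k5 = 0.0152 M⁻¹ min⁻¹)
    isomer of the product A + free catalyst ⇌ isomer of the product B + free catalyst, rate k6*[free catalyst]*[isomer of the product A] forward; the back reaction follows from the equilibrium constant (K6 = 0.74, k6 = 0.277 M⁻¹ min⁻¹)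

- which of these there is most of at the end, counted by the substrate in it, delta (substrate / isomer of the product B / target / isomer of the product A)
- which of these there is most of at the end, counted by the substrate in it, epsilon (substrate / isomer of the product B / target / isomer of the product A)
- the largest of these amounts at the end, in percent of the substrate charged, delta
- the largest of these amounts at the end, in percent of the substrate charged, epsilon

The closed ring gives equilibrium shares: substrate s = 36.1%, next isomer of the product A at 26.1%. Impurity takes its catalyst first: in epsilon, at the start, substrate uses catalyst at hardly any of impurity's rate. That leaves live catalyst L of 210 mM in delta and 231 mM in epsilon. At the ring's substrate level, L decays with lifetime τ = 60.8 min, so 80.7% of it is spent by the end.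

My quantity is N, the catalyst exposure over the run times the substrate's forward constant, which counts the substrate time constants the flask receives: 2.72 in delta and 2.99 in epsilon. Large N means thermodynamic control, small N kinetic control.

Spending L entirely gives the bound from below, s times the charge remaining: 33.5% in delta, 33.3% in epsilon, above isomer of the product A's share. Spending the fraction reckoned gives my figures, 34.0% in delta and 33.8% in epsilon. Adding the excess left after N gives the bound from above: 38.2% in delta, 37.0% in epsilon.

The forecast names substrate in delta and substrate in epsilon, at 33.6% and 33.4%, expecting the flasks to “essentially reach that equilibrium in both runs”. Both values lie inside my brackets, below my figures.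

The flask gives substrate at 33.8% in delta and substrate at 33.5% in epsilon, both inside the brackets.

So epsilon, with N of 2.99, ends 0.20 percentage points above its floor. The neighbouring flask is epsilon with 0.12 M of free catalyst. Its L is 51.0 mM. Its substrate ends at 48.4%, above its ring share, so epsilon's lifetime does not carry over, and I reckon τ at that end level instead: 45.3 min, with 89.0% of L spent. That gives N = 0.543, less than epsilon's. The bracket of this neighbouring flask runs from 35.4% to 72.7%. Isomer of the product A there reaches 12.2%.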